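**Assumption:** the target has no stereocentre and is achiral, so there is no enantiomer to control; the route only has to deliver the correct substitution pattern.

**Retrosynthetic overview**
1. No ring is formed: the benzene ring, the CHO and both OH groups are bought intact as 3,4-dihydroxybenzaldehyde.
2. The only disconnections are the three C–Br bonds, each made by electrophilic aromatic substitution.
3. Every free ring position of the starting material (numbered with CHO = C1, OH at C3 and C4) is ortho or para to an OH: C5 ortho to 4-OH, C6 para to 3-OH, C2 ortho to 3-OH.
4. The expected order is C5, then C6, then C2, all in one flask; because all three positions end up brominated, regiochemistry cannot go wrong.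

**Step 1**
Reactants: 1 3,4-dihydroxybenzaldehyde (protocatechualdehyde)
Product: 4 2,3,6-tribromo-4,5-dihydroxybenzaldehyde, via monobromide 2 (not isolated), via dibromide 3 (not isolated)
Conditions: Br2 (3.2 equiv, added dropwise), AcOH, 20 °C then 60 °C; pour into ice-water, filter, recrystallise
Reagents that add atoms: bromine, BrBr
Why: Threefold electrophilic aromatic bromination, in which the two phenolic OH groups override the deactivating CHO and direct Br to the only three free positions (each ortho or para to an OH), so exhaustive substitution can only give 4; no stereocentre is formed.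

**Compound list**
1 | 3,4-dihydroxybenzaldehyde | O=Cc1ccc(O)c(O)c1 | starting material
2 | 3-bromo-4,5-dihydroxybenzaldehyde (monobromide) | O=Cc1cc(O)c(O)c(Br)c1 | intermediate
3 | 2,3-dibromo-4,5-dihydroxybenzaldehyde (dibromide) | O=Cc1cc(O)c(O)c(Br)c1Br | intermediate
4 | 2,3,6-tribromo-4,5-dihydroxybenzaldehyde | O=Cc1c(Br)c(O)c(O)c(Br)c1Br | target

**Total step count:** 1
**Longest linear sequence:** 1 step

**Steps most likely to fail**
The route has a single step, so step 1 is the only one that can be ranked. Its failure modes, most likely first, are:
- **Stalling at the dibromide.** The last position is flanked by OH and CHO on a ring that already carries two Br.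
- **Loss of the formyl group.** Ipso-bromination at C1, which is para to the 4-OH, would remove the CHO.
- **Oxidation of the catechol.** Br2 can oxidise the catechol to the o-quinone; washing the crude solid with dilute aqueous NaHSO3 would reduce it back.

Fallback for step 1: this fallback sets out from 1 and comes back to the route at 4. It replaces the aldehyde, during the bromination, by a nitrile that can neither be lost by ipso-substitution nor be oxidised. Heating 1 with NH2OH·HCl in N-methylpyrrolidone at 110 °C gives (E)-3,4-dihydroxybenzaldehyde oxime F1, which dehydrates in the same flask to 3,4-dihydroxybenzonitrile F2. Br2 (3.2 equiv) in AcOH at 20 °C then 60 °C takes F2 through 3-bromo-4,5-dihydroxybenzonitrile F3 and 2,3-dibromo-4,5-dihydroxybenzonitrile F4 to 2,3,6-tribromo-4,5-dihydroxybenzonitrile F5. The linear nitrile also crowds the two flanking positions less than CHO does. Partial reduction of F5 with i-Bu2AlH (4 equiv, two of them consumed by the phenols) in toluene/THF at −78 °C to 0 °C, then work-up with 2 M HCl, releases 2,3,6-tribromo-4,5-dihydroxybenzaldimine F6. F6 hydrolyses at once to 4; the aryl bromides are untouched at this temperature.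

**Further compounds**
F1 | step 1 | (E)-3,4-dihydroxybenzaldehyde oxime | O/N=C/c1ccc(O)c(O)c1
F2 | step 1 | 3,4-dihydroxybenzonitrile | N#Cc1ccc(O)c(O)c1
F3 | step 1 | 3-bromo-4,5-dihydroxybenzonitrile | N#Cc1cc(O)c(O)c(Br)c1
F4 | step 1 | 2,3-dibromo-4,5-dihydroxybenzonitrile | N#Cc1cc(O)c(O)c(Br)c1Br
F5 | step 1 | 2,3,6-tribromo-4,5-dihydroxybenzonitrile | N#Cc1c(Br)c(O)c(O)c(Br)c1Br
F6 | step 1 | 2,3,6-tribromo-4,5-dihydroxybenzaldimine | N=Cc1c(Br)c(O)c(O)c(Br)c1Br
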